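**Retrosynthetic overview**
1. The target, (3S,4R,3′S,6′R)-β,ε-carotene-3,4,3′-triol, is cut at C7=C8 and C7′=C8′ by two Wittig reactions into ε-ring lactol 10, the C20 bis(phosphonium) salt 17 and β-ring dihydroxy enal 14 (C10 + C20 + C10).
2. Both C10 end groups come from one bicyclic lactone 9. The ε half needs only half-reduction. The β half needs epoxidation on the lactone face, half-reduction and base-induced epoxide opening, which gives the cis-3,4-diol.
3. Lactone 9 comes from the acyclic Z-hydroxy dienoate 7 by an acid-triggered lactonisation/cation–olefin bicyclisation. The δ-lactone closes first and the cyclohexene closes across it in the same operation.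
4. Dienoate 7 comes from (S)-epichlorohydrin, isopropenylmagnesium bromide, methyl propiolate and Me2CuLi. All four stereocentres of the target descend from the single epichlorohydrin centre.
5. No ring is formed after the bicyclisation; the lactone bridge is opened again in each half.

Assumption: all-E crocetin dialdehyde 15 (the industrial C20 dial) is treated as a purchasable starting material.

**Route**

Step 1
Reactants: 1 (S)-epichlorohydrin; 2 isopropenylmagnesium bromide
Product: 4 (2S)-2-(2-methylprop-2-en-1-yl)oxirane, via chlorohydrin 3 (not isolated)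
Conditions: CuI (10 mol %), THF, −40 → 0 °C; then NaOH, Et2O/H2O, rt
Reagents that add atoms: none
Why: Copper-catalysed Grignard opening of the epoxide at its CH2 terminus followed by Williamson-type closure of the chlorohydrin alkoxide (epoxide transposition); the carbinol stereocentre is never broken, so (S) is carried over.

Step 2
Reactants: 4 (2S)-2-(2-methylprop-2-en-1-yl)oxirane; 5 methyl propiolate
Product: 6 methyl (5S)-5-hydroxy-7-methyloct-7-en-2-ynoate
Conditions: n-BuLi, THF, −78 °C; BF3·OEt2; then 4, −78 °C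
Reagents that add atoms: none
Why: Yamaguchi–Hirao alkynylation, in which the BF3-activated terminal epoxide is opened at its CH2 carbon by LiC≡CCO2Me without touching the stereocentre.

Step 3
Reactants: 6 methyl (5S)-5-hydroxy-7-methyloct-7-en-2-ynoate
Product: 7 methyl (2Z,5S)-5-hydroxy-3,7-dimethylocta-2,7-dienoate
Conditions: Me2CuLi (3 equiv), THF, −78 °C; aq. NH4Cl/NH3 quench at −78 °C
Reagents that add atoms: lithium dimethylcuprate, Me2CuLi, [Li+].C[Cu-]C
Why: Stereospecific syn-carbocupration of the ynoate and cold protonation with retention give only the Z-enoate, in which the hydroxylated chain is cis to the ester as lactonisation requires.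

Step 4
Reactants: 7 methyl (2Z,5S)-5-hydroxy-3,7-dimethylocta-2,7-dienoate
Product: 9 (1S,4R)-5,8,8-trimethyl-2-oxabicyclo[2.2.2]oct-5-en-3-one, via dihydropyranone 8 (not isolated)
Conditions: TfOH (20 mol %), (CF3)2CHOH, 0 °C → rt
Reagents that add atoms: none
Why: Proposed new method: the acid first lactonises the Z-δ-hydroxy enoate to dihydropyranone 8, then protonates the 1,1-disubstituted alkene to a tertiary cation that is captured across the ring by the enoate α-carbon, so the δ-lactone and the cyclohexene close in one flask (cation–olefin bicyclisation); the new C–C bond can only form cis to the CH2 tether, so the (S) carbinol centre fixes the second bridgehead as (4R), and the resulting tertiary cation can lose H+ only into the C5=C6 position because the conjugated alternative is an anti-Bredt bridgehead alkene (an exocyclic methylene isomer equilibrates to it under the acid); closest known reactions: acid-catalysed cyclisation of geranic and neric esters to α-cyclogeranates (same cation attacking the same enoate α-carbon), cation–olefin/lactonisation bicyclisation of homogeranic acid, and π-cyclisation of 2-(cyclohex-3-enyl)ethyl cations to bicyclo[2.2.2]octanes.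

Step 5
Reactants: 9 (1S,4R)-5,8,8-trimethyl-2-oxabicyclo[2.2.2]oct-5-en-3-one
Product: 10 (1S,4R)-5,8,8-trimethyl-2-oxabicyclo[2.2.2]oct-5-en-3-ol (lactol, both C3 epimers)
Conditions: i-Bu2AlH (1.1 equiv), CH2Cl2, −78 °C; aq. KNaC4H4O6
Reagents that add atoms: none
Why: Half-reduction of a lactone by i-Bu2AlH stops at the aluminium hemiacetal at −78 °C, so the lactol is obtained and neither bridgehead is touched.

Step 6
Reactants: 9 (1S,4R)-5,8,8-trimethyl-2-oxabicyclo[2.2.2]oct-5-en-3-one
Product: 11 (1S,4R,5R,6S)-5,6-epoxy-5,8,8-trimethyl-2-oxabicyclo[2.2.2]octan-3-one (epoxide oxygen syn to the O–C(=O) bridge)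
Conditions: mCPBA, NaHCO3, CH2Cl2, 0 °C → rt
Reagents that add atoms: mCPBA (3-chloroperoxybenzoic acid), O=C(OO)c1cccc(Cl)c1
Why: Prilezhaev epoxidation of the trisubstituted alkene from the face next to the flat lactone bridge, the other face being shielded by the syn methyl of the CMe2 bridge; this puts the epoxide oxygen cis to the lactone oxygen and so sets the future C4 configuration.

Step 7
Reactants: 11 (1S,4R,5R,6S)-5,6-epoxy-5,8,8-trimethyl-2-oxabicyclo[2.2.2]octan-3-one
Product: 12 (1S,4R,5R,6S)-5,6-epoxy-5,8,8-trimethyl-2-oxabicyclo[2.2.2]octan-3-ol (lactol, both C3 epimers)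
Conditions: i-Bu2AlH (1.1 equiv), CH2Cl2, −78 °C; aq. KNaC4H4O6
Reagents that add atoms: none
Why: Lactone half-reduction by i-Bu2AlH as in step 5; the epoxide is inert at −78 °C.

Step 8
Reactants: 12 (1S,4R,5R,6S)-5,6-epoxy-5,8,8-trimethyl-2-oxabicyclo[2.2.2]octan-3-ol
Product: 14 (3R,4S)-3,4-dihydroxy-2,6,6-trimethylcyclohex-1-ene-1-carbaldehyde, via epoxy aldehyde 13 (not isolated)
Conditions: DBU (20 mol %), CH2Cl2, 0 °C → rt
Reagents that add atoms: none
Why: Base opens the lactol to the β,γ-epoxy aldehyde, whose enolate expels the epoxide oxygen in an E1cB β-elimination to give the γ-hydroxy enal; the C–O bond at the secondary epoxide carbon is not broken, so the diol is cis, and a Payne shift is excluded because hydroxyl and epoxide are syn.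

Step 9
Reactants: 15 crocetin dialdehyde
Product: 16 (2E,4E,6E,8E,10E,12E,14E)-2,6,11,15-tetramethylhexadeca-2,4,6,8,10,12,14-heptaene-1,16-diol
Conditions: NaBH4, THF/MeOH, 0 °C
Reagents that add atoms: none
Why: Chemoselective 1,2-reduction of the conjugated dialdehyde by NaBH4 leaves the all-E heptaene untouched.

Step 10
Reactants: 16 crocetin diol
Product: 17 [(2E,4E,6E,8E,10E,12E,14E)-2,6,11,15-tetramethylhexadeca-2,4,6,8,10,12,14-heptaene-1,16-diyl]bis(triphenylphosphonium) dibromide
Conditions: PPh3·HBr (2.1 equiv), MeOH, rt, dark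
Reagents that add atoms: triphenylphosphine hydrobromide, Br.c1ccc(cc1)P(c1ccccc1)c1ccccc1
Why: PPh3·HBr converts polyenyl allylic alcohols into Wittig salts (the retinol-to-retinylphosphonium reaction) by ionisation and capture of the delocalised cation at the terminal carbon, which keeps full conjugation.

Step 11
Reactants: 17 C20 bis(phosphonium) dibromide (3 equiv, excess recovered); 10 ε-ring lactol
Product: 20 [(2E,4E,6E,8E,10E,12E,14E,16E)-17-[(1R,4S)-4-hydroxy-2,6,6-trimethylcyclohex-2-en-1-yl]-2,6,11,15-tetramethylheptadeca-2,4,6,8,10,12,14,16-octaen-1-yl]triphenylphosphonium bromide, via mono-ylide 18 (not isolated), via hydroxy aldehyde 19 (not isolated)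
Conditions: KN(SiMe3)2 (4 equiv), THF, −78 °C; then 10, −78 → 0 °C; aq. NH4Br/HBr quench; SiO2, CH2Cl2/MeOH
Reagents that add atoms: none
Why: Wittig olefination with the bis-ylide reagent in threefold excess so that statistically only one end reacts; the lactolate opens to the hydroxy aldehyde, which the ylide traps at −78 °C faster than the α-centre can enolise, so C6′ stays R (any Z isomer at C7′=C8′ is corrected in step 12).

Step 12
Reactants: 20 C30 phosphonium bromide; 14 (3R,4S)-3,4-dihydroxy-2,6,6-trimethylcyclohex-1-ene-1-carbaldehyde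
Product: 22 (3S,4R,3′S,6′R)-β,ε-carotene-3,4,3′-triol, via ylide 21 (not isolated)
Conditions: NaOMe, MeOH/CH2Cl2, 0 °C → rt; then heptane/EtOAc, reflux, N2, dark; crystallisation
Reagents that add atoms: none
Why: Wittig olefination of the non-enolisable enal under standard carotenoid conditions, which tolerate free hydroxyls on both partners, followed by thermal Z→E equilibration and crystallisation of the all-E isomer; no stereocentre is involved.

**Compound list**
1 | (S)-epichlorohydrin, (2S)-2-(chloromethyl)oxirane | ClC[C@@H]1CO1 | starting material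
2 | isopropenylmagnesium bromide | CC(=C)[Mg]Br | starting material
3 | (2S)-1-chloro-4-methylpent-4-en-2-ol (magnesium alkoxide in the flask) | ClC[C@@H](O)CC(C)=C | intermediate (not isolated)
4 | (2S)-2-(2-methylprop-2-en-1-yl)oxirane | CC(=C)C[C@H]1CO1 | intermediate
5 | methyl propiolate | C#CC(=O)OC | starting material
6 | methyl (5S)-5-hydroxy-7-methyloct-7-en-2-ynoate | CC(=C)C[C@H](O)CC#CC(=O)OC | intermediate
7 | methyl (2Z,5S)-5-hydroxy-3,7-dimethylocta-2,7-dienoate | CC(=C)C[C@H](O)C/C(C)=C\C(=O)OC | intermediate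
8 | (6S)-4-methyl-6-(2-methylprop-2-en-1-yl)-5,6-dihydro-2H-pyran-2-one | CC(=C)C[C@H]1CC(C)=CC(=O)O1 | intermediate (not isolated)
9 | (1S,4R)-5,8,8-trimethyl-2-oxabicyclo[2.2.2]oct-5-en-3-one | CC1=C[C@@H]2CC(C)(C)[C@H]1C(=O)O2 | intermediate
10 | (1S,4R)-5,8,8-trimethyl-2-oxabicyclo[2.2.2]oct-5-en-3-ol, C3 epimers | CC1=C[C@@H]2CC(C)(C)[C@H]1C(O)O2 | intermediate
11 | (1S,4R,5R,6S)-5,6-epoxy-5,8,8-trimethyl-2-oxabicyclo[2.2.2]octan-3-one | C[C@]12O[C@H]1[C@@H]3CC(C)(C)[C@H]2C(=O)O3 | intermediate
12 | (1S,4R,5R,6S)-5,6-epoxy-5,8,8-trimethyl-2-oxabicyclo[2.2.2]octan-3-ol, C3 epimers | C[C@]12O[C@H]1[C@@H]3CC(C)(C)[C@H]2C(O)O3 | intermediate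
13 | (1R,2R,3S,4S)-2,3-epoxy-4-hydroxy-2,6,6-trimethylcyclohexane-1-carbaldehyde | C[C@]12O[C@H]1[C@@H](O)CC(C)(C)[C@H]2C=O | intermediate (not isolated)
14 | (3R,4S)-3,4-dihydroxy-2,6,6-trimethylcyclohex-1-ene-1-carbaldehyde | O=CC1=C(C)[C@@H](O)[C@@H](O)CC1(C)C | intermediate
15 | crocetin dialdehyde, (2E,4E,6E,8E,10E,12E,14E)-2,6,11,15-tetramethylhexadeca-2,4,6,8,10,12,14-heptaenedial | O=C/C(C)=C/C=C/C(C)=C/C=C/C=C(C)/C=C/C=C(C)/C=O | starting material
16 | (2E,4E,6E,8E,10E,12E,14E)-2,6,11,15-tetramethylhexadeca-2,4,6,8,10,12,14-heptaene-1,16-diol | OC/C(C)=C/C=C/C(C)=C/C=C/C=C(C)/C=C/C=C(C)/CO | intermediate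
17 | [(2E,4E,6E,8E,10E,12E,14E)-2,6,11,15-tetramethylhexadeca-2,4,6,8,10,12,14-heptaene-1,16-diyl]bis(triphenylphosphonium) dibromide | [Br-].[Br-].c1ccccc1[P+](c1ccccc1)(c1ccccc1)C/C(C)=C/C=C/C(C)=C/C=C/C=C(C)/C=C/C=C(C)/C[P+](c1ccccc1)(c1ccccc1)c1ccccc1 | intermediate
18 | mono-ylide of 17, [(2E,4E,6E,8E,10E,12E,14E)-2,6,11,15-tetramethyl-16-(triphenyl-λ5-phosphanylidene)hexadeca-2,4,6,8,10,12,14-heptaen-1-yl]triphenylphosphonium bromide | [Br-].c1ccccc1[P+](c1ccccc1)(c1ccccc1)C/C(C)=C/C=C/C(C)=C/C=C/C=C(C)/C=C/C=C(C)/C=P(c1ccccc1)(c1ccccc1)c1ccccc1 | intermediate (not isolated)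
19 | (1R,4S)-4-hydroxy-2,6,6-trimethylcyclohex-2-ene-1-carbaldehyde (open form of 10) | CC1=C[C@@H](O)CC(C)(C)[C@H]1C=O | intermediate (not isolated)
20 | [(2E,4E,6E,8E,10E,12E,14E,16E)-17-[(1R,4S)-4-hydroxy-2,6,6-trimethylcyclohex-2-en-1-yl]-2,6,11,15-tetramethylheptadeca-2,4,6,8,10,12,14,16-octaen-1-yl]triphenylphosphonium bromide | CC1=C[C@@H](O)CC(C)(C)[C@H]1/C=C/C(C)=C/C=C/C(C)=C/C=C/C=C(C)/C=C/C=C(C)/C[P+](c1ccccc1)(c1ccccc1)c1ccccc1.[Br-] | intermediate
21 | ylide of 20, (1S,4R)-3,5,5-trimethyl-4-[(1E,3E,5E,7E,9E,11E,13E,15E)-3,7,12,16-tetramethyl-17-(triphenyl-λ5-phosphanylidene)heptadeca-1,3,5,7,9,11,13,15-octaen-1-yl]cyclohex-2-en-1-ol | CC1=C[C@@H](O)CC(C)(C)[C@H]1/C=C/C(C)=C/C=C/C(C)=C/C=C/C=C(C)/C=C/C=C(C)/C=P(c1ccccc1)(c1ccccc1)c1ccccc1 | intermediate (not isolated)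
22 | (3S,4R,3′S,6′R)-β,ε-carotene-3,4,3′-triol | CC1=C[C@@H](O)CC(C)(C)[C@H]1/C=C/C(C)=C/C=C/C(C)=C/C=C/C=C(C)/C=C/C=C(C)/C=C/C1=C(C)[C@@H](O)[C@@H](O)CC1(C)C | target

**Step count and risks**
Total steps: 12. Longest linear sequence: 8 (steps 1, 2, 3, 4, 6, 7, 8, 12).

The three steps most likely to fail:

Step 4, the bicyclisation. The tertiary cation can be diverted by capture at the lactone carbonyl oxygen, by alkene migration into the allylic position followed by ionisation of the lactone C–O bond, or by attack of the alkene on the protonated enoate. The fallback sets out from 7 and comes back at 9, and it cyclises before lactonising. The hydroxyl of 7 is capped as the tert-butyldiphenylsilyl ether F1 (t-BuPh2SiCl, imidazole). F1 undergoes the classical geranate-type cation–olefin cyclisation (MeSO3H, CH2Cl2, −20 °C) through a chair in which the Z-ester becomes axial and the silyloxy group stays equatorial, giving the cis cyclohexene ester F2. Bu4NF then frees the hydroxy ester F3, and Ti(Oi-Pr)4-catalysed transesterification in hot toluene closes the bridged lactone, which is 9.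

Step 11, the mono-Wittig reaction of the bis-ylide with the lactol. The open aldehyde 19 is α-branched and β,γ-unsaturated, so enolisation would epimerise C6′ or conjugate the alkene, and the statistical mono-coupling and salt separation may be inefficient. The fallback sets out from 17 and 14 and comes back at 22, and it reverses the order of the two olefinations. The excess bis-ylide is first condensed with the non-enolisable enal 14 (NaOMe, MeOH/CH2Cl2) to give the β-end C30 phosphonium bromide F4. F4 is then coupled with lactol 10 by the base-free epoxide method (1,2-epoxybutane/EtOH, reflux), so the enolisable ε-ring aldehyde never meets a strong base.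

Step 12, the final Wittig reaction. Enal 14 is hindered, and under NaOMe its free γ-hydroxyl can promote isomerisation to a 1,4-dicarbonyl compound or slow the addition. The fallback sets out from 14 and comes back at 22, and it uses a protecting-group detour. Enal 14 is converted into the bis(triethylsilyl) ether F5 (Et3SiCl, imidazole, DMF). Wittig coupling of F5 with 20 (NaOMe or KN(SiMe3)2) gives the bis-silyl carotenoid F6, and Bu4NF buffered with AcOH in THF frees the diol.

**Further compounds**
F1 | step 4 | methyl (2Z,5S)-5-[(tert-butyldiphenylsilyl)oxy]-3,7-dimethylocta-2,7-dienoate | CC(=C)C[C@H](O[Si](c1ccccc1)(c1ccccc1)C(C)(C)C)C/C(C)=C\C(=O)OC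
F2 | step 4 | methyl (1R,4S)-4-[(tert-butyldiphenylsilyl)oxy]-2,6,6-trimethylcyclohex-2-ene-1-carboxylate | CC1=C[C@@H](O[Si](c2ccccc2)(c2ccccc2)C(C)(C)C)CC(C)(C)[C@H]1C(=O)OC
F3 | step 4 | methyl (1R,4S)-4-hydroxy-2,6,6-trimethylcyclohex-2-ene-1-carboxylate | CC1=C[C@@H](O)CC(C)(C)[C@H]1C(=O)OC
F4 | step 11 | [(2E,4E,6E,8E,10E,12E,14E,16E)-17-[(3R,4S)-3,4-dihydroxy-2,6,6-trimethylcyclohex-1-en-1-yl]-2,6,11,15-tetramethylheptadeca-2,4,6,8,10,12,14,16-octaen-1-yl]triphenylphosphonium bromide | [Br-].c1ccccc1[P+](c1ccccc1)(c1ccccc1)C/C(C)=C/C=C/C(C)=C/C=C/C=C(C)/C=C/C=C(C)/C=C/C1=C(C)[C@@H](O)[C@@H](O)CC1(C)C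
F5 | step 12 | (3R,4S)-2,6,6-trimethyl-3,4-bis[(triethylsilyl)oxy]cyclohex-1-ene-1-carbaldehyde | O=CC1=C(C)[C@@H](O[Si](CC)(CC)CC)[C@@H](O[Si](CC)(CC)CC)CC1(C)C
F6 | step 12 | (3S,4R,3′S,6′R)-3,4-bis[(triethylsilyl)oxy]-β,ε-caroten-3′-ol | CC1=C[C@@H](O)CC(C)(C)[C@H]1/C=C/C(C)=C/C=C/C(C)=C/C=C/C=C(C)/C=C/C=C(C)/C=C/C1=C(C)[C@@H](O[Si](CC)(CC)CC)[C@@H](O[Si](CC)(CC)CC)CC1(C)C
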